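No rate constant of this flask is given, so the runs must stand in for the constants, and a time has to be read from them instead of reckoned from a constant.

all flasks: free catalyst 1.5 mM
- beta: starting material 0.30 M; reagent 0.27 M; protic impurity 0.060 M; the very flask that is asked about, followed so far
- zeta: starting material 0.45 M; reagent 0.27 M; protic impurity 0.060 M; run made earlier
- flask: starting material 0.30 M; reagent 0.270 M; protic impurity 0.0600 M

| run | time / s | target / % | starting material / % |
|---|---|---|---|
| beta | 10.0 | 7 | 88 |
| beta | 12.0 | 14 | 88 |
| beta | 20.0 | 18 | 78 |
| beta | 40.0 | 29 | 60 |
| beta | 60.0 | 40 | 51 |
| zeta | 10.0 | 9 | 89 |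
| zeta | 12.0 | 11 | 88 |
| zeta | 20.0 | 15 | 84 |
| zeta | 40.0 | 21 | 70 |
| zeta | 60.0 | 31 | 58 |

(scatter of a reading: 2 percentage points)

1. apparent order in reagent when 5.0 % of the starting material are converted (percent change of the rate of making target for one percent more reagent charged)

In the beta run, target rises from 18 % at 20.0 s to 40 % at 60.0 s. With 1.5 mM of catalyst charged, that reading is one target per catalyst every 0.909 s. This time, the charged catalyst divided by the rate of making target, is the turnover time τ.

Where a catalyst passes through steps one after another without return, τ is the sum of its waits. The apparent order in reagent is then the share of τ spent waiting for reagent, and an order of one would make that wait the rate-limiting step.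

If one reagent goes per target, reagent in the beta run falls from 0.216 M at 20.0 s to 0.150 M at 60.0 s, so a turn that was purely a wait for reagent would stretch by a factor of 1.44. Yet target gains 11 percentage points in the first half of that span and 11 points in the second. Each reading scatters by 2 points, so this is a leaning and not a measurement, and no run changes the reagent charge. The reckoning here commits to an order below 0.5.

The forecast puts the order at 0.7, within 0.2 to 1.4: “neither run varied reagent, so this is a guess”.

The simulation gives 0.17, which is less than that 0.5.

    starting material + free catalyst ⇌ catalyst intermediate A (K = 110 M⁻¹, k = 14.0 M⁻¹ s⁻¹)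
    catalyst intermediate A ⇌ catalyst intermediate B (K = 4.30, k = 8.40 s⁻¹)
    reagent + catalyst intermediate B → catalyst intermediate C (k = 55.0 M⁻¹ s⁻¹)
    catalyst intermediate C → free catalyst + target (k = 230 s⁻¹)
    2 catalyst intermediate A ⇌ resting dimer, settled at all times (K = 1300 M⁻¹)
    starting material + protic impurity → quenched substrate (k = 0.0470 M⁻¹ s⁻¹)

At the 0.150 M of reagent reckoned for 60.0 s in the beta run, one meeting of catalyst intermediate B with reagent takes 0.121 s, shorter than the τ of 0.909 s read up to that time, which makes it 0.133 of τ. At 0.250 min the flask holds 12.5 % of its catalyst as catalyst intermediate B and 46.1 % as free catalyst. In the zeta run, target gains 16 points between 20.0 s and 60.0 s, so τ reads 0.833 s, close to the beta reading, and with the 0.131 M of reagent reckoned the same way for 60.0 s, the same meeting is 0.167 of that τ.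

Readings and results were generated by integration for an exercise; noise was put on by code.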